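In the dawn run, the gain of isomer of the product per unit of target was 0.214 min⁻¹ between 0.833 min and 1.50 min, but less, 0.0516 min⁻¹, between 3.00 min and 4.00 min. Two of us dispute what that means for the new flask.

- dawn: starting material 0.25 M; capture agent 2.5 mM; protic impurity 5 mM; run made earlier
- flask: starting material 0.25 M; capture agent 5.00 mM; protic impurity 5.00 mM; time 20 min

dawn run (percent of the starting material charged)

| time / min | target / % | isomer of the product / % |
|---|---|---|
| 0.833 | 17.7 | 2.9 |
| 1.50 | 31.3 | 6.4 |
| 2.50 | 46.1 | 10.3 |
| 3.00 | 52.2 | 12.6 |
| 4.00 | 60.2 | 15.5 |

(standard deviation of a reading: 0.3 percentage points)

- share of target in target plus isomer of the product at 12 s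
- share of target in target plus isomer of the product at 2.0 min
- share of target in target plus isomer of the product at 20 min

- what was read earlier has a scatter of 0.3 percentage points, one standard deviation
- a reading or a percentage of target counts all its forms, free or not
- no earlier run changes the charge of capture agent; that part of a forecast is a guess

My colleague holds a chain: target decays first order into isomer of the product. Over the whole dawn run he reads a mean constant of 0.102 min⁻¹, so a half-life of target of 6.80 min. He carries the share at 4.00 min on to 20 min with that decay and gets 15.5%.

I answer that a chain needs that gain per unit of target to stay constant, and it fell. I hold a split instead. The first dawn reading has a share of 85.9%. In the dawn run, between 0.833 min and 1.50 min new product is 79.5% target, and between 2.50 min and 4.00 min it is 73.1%. I carry this marginal share, target gained in a window over target plus isomer gained there; the field says instantaneous selectivity.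

Since 79.5% lies below 85.9%, I put the share at 12 s above 85.9%. From the two dawn readings around 2.0 min I read 82.3%. At 4.00 min of the dawn run, 24.3% of the charge is in neither product; if it divides by 73.1%, my end share is 78.0%. The capture agent is a guess: I leave it out.

The forecast, on my side, reads 88%, 82.6% and 77.5%, with “simple decay of target to isomer looks unlikely”, and its end value is a little lower than mine. The flask gives 91.8%, 82.1% and 73.6%.

    starting material → open intermediate (k = 0.433 min⁻¹)
    open intermediate ⇌ target (K = 1.71, k = 8.14 min⁻¹)
    open intermediate ⇌ isomer of the product (K = 32.2, k = 0.531 min⁻¹)
    open intermediate + capture agent → trapped intermediate (k = 3.85 L mol⁻¹ min⁻¹)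
    crystals ⇌ target, rate k5*(cs5 - [target]) while solid is left; crystals form when [target] > cs5 (solubility = 6.30 mM, k = 1.84 min⁻¹)
    starting material + protic impurity → quenched substrate (k = 1080 L mol⁻¹ min⁻¹)

The chain's 15.5% lies below the flask's end share. In this flask the marginal share from 2.00 min to 10.0 min is 71.5%, near the dawn reading of 73.1%. Then target in this flask, all forms counted, slips from 72.6% to 70.5% of the charge, and my end value stands 4.4 percentage points above the flask's share. The chain gets its region at low charge: the neighbour charged with 0.062 M of starting material ends at a share of 33.8%, below 73.1%, and target and isomer end equal at a charge of 0.0869 M. In this flask at 20.0 min, open intermediate passes into isomer of the product with a half-life of 1.3 min by the forward step alone, shorter than the 42 min of the isomer's way back. At that time, by forward rates alone, open intermediate goes into target 15 times as fast as into isomer.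

(The runs are calculated with constants of no real substance; noise was put on by code.)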